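Readings and results are simulated on assumed constants, and the scatter is random.

How does the G share of the charge move as the charge of Q climbs from 0.10 M to 1.5 M, with X held at 23 µM and 12 h allowed?

the same everywhere: X 23 µM

| charge | Q | remark | time |
|---|---|---|---|
| gamma | 0.084 M | run made earlier |  |
| theta | 0.37 M | run made earlier |  |
| zeta | 1.1 M | run made earlier |  |
| south | 0.10 M |  | 12 h |
| north-west | 0.20 M |  | 12 h |
| west | 0.40 M |  | 12 h |
| south-west | 0.80 M |  | 12 h |
| east | 1.5 M |  | 12 h |

- gamma (time / h: G / %, Q / %): 1.00: 96.7, 0.4; 3.00: 99.9, 0.1; 6.00: 100.5, 0; 8.00: 100.9, 0.9; 12.0: 97.8, 0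
- theta (time / h: G / %, Q / %): 1.00: 14.0, 81.8; 3.00: 12.6, 71.6; 6.00: 13.3, 62.1; 8.00: 14.3, 53.9; 12.0: 14.3, 44.5
- zeta (time / h: G / %, Q / %): 1.00: 1.5, 93.1; 3.00: 0.6, 84.8; 6.00: 1.6, 70.7; 8.00: 0, 63.0; 12.0: 1.5, 49.2

(standard deviation of a reading: 1 percentage point)

- "hardly changes" means that all values lie within two and a half points (for a concentration: within two and a half percent of the largest)

* [G] at the end for south, north-west, west, south-west, east, in this order
* the shape of the row from first to last (rises, then falls / rises all the way / hardly changes / falls, then rises / falls all the way)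

In gamma the G share reads 99.9% at 3.00 h, which is the full charge within the scatter, so a share there says nothing about how the yield depends on charge. In theta G reads 14.0% at 1.00 h and 14.3% at 12.0 h, while Q falls from 81.8% to 44.5%. I therefore take the mean, 13.7%, as a final share. The same mean in zeta is 1.04%, a soft reading beside a scatter of 1 percentage point.

My scale has its zero at first order: with X and the time fixed, a step first order in Q converts the same share at any charge, so the slope is zero. A fixed amount of G per flask makes the share fall as the inverse of the charge, which is slope one. Theta to zeta gives 2.37, and this yield slope, the drop in the logarithm of the G share per unit rise in the logarithm of the charge, is what I carry. It stands above one, so between theta and zeta more Q gives less G.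

Run from theta, the slope reaches the full charge near 0.160 M, so I expect a crest there. My shares are 58.7% for north-west, 11.4% for west and 0.499% for east. North-west, just past that crest, is the flask to watch.

The forecast gives 0.1 M, 0.12 M, 0.046 M, 0.021 M and 0.011 M, with the shape rises, then falls, and says “This indicates strong substrate inhibition with a fixed enzyme lifetime.” For east its share of 0.733% stands above mine.

The flasks end at G shares of 98.6%, 94.9%, 10.9%, 1.57% and 0.265%, which are 0.0986 M, 0.190 M, 0.0434 M, 0.0126 M and 0.00397 M of G, and the shape is rises, then falls.

    Q + X → G + X, rate k1*[Q]*[X]/(1 + ([Q]/Km1) + ([Q]/Ksi1)^2) (30.0 mM, 0.0860 M, k = 170 /M/s)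
    Q → L (k = 1.60 × 10⁻⁵ /s)
    Q + X → E (k = 0.00280 /M/s)

West ends at 10.9% against my 11.4%, but north-west ends at 94.9% against my 58.7%; from west to east the slope is 2.81, steeper than the 2.37 I carried. North-west ends with X at 16.8% and Q at 0%, whereas west ends with X at 0% and Q at 44.6%. The largest single effect is the path from Q + X to E: the run without it changes the shape and lifts the G share in east from 0.265% to 70.8%.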